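The partner comes first in our reading of these runs: does its charge move the rate in proportion?

| flask | starting material | partner | time |
|---|---|---|---|
| epsilon | 200 mM | 220 mM |  |
| eta | 200 mM | 110 mM |  |
| delta | 400 mM | 220 mM |  |
| alpha | 920 mM | 220 mM | 9.4 min |

- epsilon run (time / min: [target] / mM): 0.38: 8.0; 0.72: 12.5; 1.4: 24.4; 2.6: 39.5; 4.9: 58.1; 9.4: 70.9
- eta run (time / min: [target] / mM): 0.38: 4.8; 0.72: 6.0; 1.4: 12.6; 2.6: 19.9; 4.9: 30.8; 9.4: 43.4
- delta run (time / min: [target] / mM): 0.38: 12.2; 0.72: 22.4; 1.4: 38.1; 2.6: 59.5; 4.9: 87.7; 9.4: 101.5

(scatter of a reading: 1 mM)

- Overall: starting material + partner -> target.
- Constant volume, constant temperature.
- Bound and free are read together.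
- An order is taken over about fifteen percent of the charge, up and down.

1. the exponent of [partner] in the starting rate at the charge of the epsilon run (at the point where two percent of the starting material have become target)
2. the exponent of [starting material] in the starting rate at the charge of the epsilon run (at the point where two percent of the starting material have become target) (one fixed amount of target, the same in the runs compared)
3. target in the alpha run at 9.4 min, as a share of the starting material charged

We work in logarithms, since an exponent is the logarithm of a rate ratio over the logarithm of the charge ratio. Early amounts of target at one time stand in for early rates. The eta run holds half the partner of the epsilon run and reads 12.6 mM of target at 1.4 min, where the epsilon run reads 24.4 mM. The exponent of c(partner) therefore reads 0.953, close to proportion.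

Does the starting material behave likewise? The delta run holds twice the starting material of the epsilon run and reads 38.1 mM of target at 1.4 min, where the epsilon run reads 24.4 mM, so the exponent of c(starting material) reads 0.643. In these readings, extra starting material buys less than its proportion. Both are readings across a factor of two, at one time and not at one amount of target, and that factor is wider than the span asked for.

Can a starting exponent then carry us to 9.4 min in the alpha run? Not directly: the epsilon run gains 17.4 mM min⁻¹ on average up to 1.4 min and just 2.84 mM min⁻¹ over its last interval. We need an exponent read late. The last delta reading against the last epsilon reading gives 0.518 for the late exponent, the power of the starting-material charge that c(target) at 9.4 min follows at fixed partner. It stands below the starting exponent.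

Carrying it from the delta charge to the alpha charge, our own reckoning gives 156 mM, which is 17.0% of the charge. That lies under the 220 mM of partner, the limiting reagent in the alpha run.

The forecast gives 1 and 0.85 for the exponents and 16.5% for the alpha run, between 13.5% and 19%, noting that “The slowdown follows target formed rather than elapsed time”. Its share stands a little below ours, and its exponent of c(starting material) stands above our reading.

The flask gives 1.1, 0.75 and 14.4%.

    2 partner ⇌ reagent dimer, settled at all times (56.50 M⁻¹)
    starting material + reagent dimer → target + partner (1.908 M⁻¹ min⁻¹)
    2 starting material ⇌ idle substrate dimer, settled at all times (2.680 M⁻¹)
    target + partner → side product (1.944 M⁻¹ min⁻¹)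

The alpha run holds 133 mM of target at 9.4 min, so from the delta reading the late exponent over this span comes to 0.323, below the carried 0.518. The alpha run loses target to the step from target and partner to side product: the simulated alpha run without that step gives 20.4% in place of 14.4%. That is 188 mM, and held against the same delta reading, which keeps its step, its late exponent is 0.740.

All runs are calculated from invented constants, noise included.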